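The E–O–F and F–O–G ethers are cut back to aryl esters, and everything else follows from that. In both links the oxygen sits on C4 of one ring, between two methoxy-bearing carbons, and is bonded to C1 of the next ring, the CH-flanked carbon that is the carboxyl position of syringic and gallic acid. The precursor is therefore a linear triester: methyl syringate acylated on O4 by a syringoyl unit whose O4 bears a 3,4,5-trimethoxybenzoyl group. One nickel-catalysed operation removes both ester carbonyls as CO and leaves two hindered diaryl ethers. Rings D, C, B and A are then added by copper-catalysed Ullmann couplings and Dakin oxidations, and BBr3 frees the seventeen hydroxyl groups.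

Key step: step 3

Assumption: rings are lettered A to G in the order in which they are written in the target SMILES; the target is achiral, so no step sets a stereocentre; all hydroxyl groups travel as methyl ethers, and the D–O–E link is made by copper-catalysed arylation so that CO extrusion is used only once.

Step 1
Reactants: 1 syringic acid; 2 3,4,5-trimethoxybenzoyl chloride
Product: 3 3,5-dimethoxy-4-(3,4,5-trimethoxybenzoyloxy)benzoic acid
Conditions: NaOH (2.2 equiv), H2O–acetone, 0 °C; then aq. HCl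
Reagents that add atoms: none
Why: Schotten–Baumann O-acylation, in which the dianion of the hydroxy acid reacts at the more nucleophilic phenoxide, any mixed anhydride at the carboxylate is hydrolysed in the cold alkaline medium, and the aryl ester survives the short exposure.

Step 2
Reactants: 3 3,5-dimethoxy-4-(3,4,5-trimethoxybenzoyloxy)benzoic acid; 4 methyl syringate
Product: 6 methyl 4-[3,5-dimethoxy-4-(3,4,5-trimethoxybenzoyloxy)benzoyloxy]-3,5-dimethoxybenzoate (E–F–G triester), via acid chloride 5 (not isolated)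
Conditions: (COCl)2, cat. DMF, CH2Cl2, 0 °C to rt, evaporate; then 4, Et3N, DMAP, CH2Cl2, 0 °C to rt
Reagents that add atoms: none
Why: Acid chloride formation followed by DMAP-catalysed esterification of a 2,6-dimethoxyphenol is routine depside chemistry, and the aryl ester already present is inert to oxalyl chloride.

Step 3
Reactants: 6 methyl 4-[3,5-dimethoxy-4-(3,4,5-trimethoxybenzoyloxy)benzoyloxy]-3,5-dimethoxybenzoate
Product: 9 methyl 4-[3,5-dimethoxy-4-(3,4,5-trimethoxyphenoxy)phenoxy]-3,5-dimethoxybenzoate (trimer EFG methyl ester), via E–O–F ether F–G ester 7 (not isolated), via F–O–G ether E–F ester 8 (not isolated)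
Conditions: Ni(cod)2 (20 mol%), 3,4-bis(dicyclohexylphosphino)thiophene (40 mol%), K3PO4, m-xylene, 150 °C, slow argon sweep
Reagents that add atoms: none
Why: Proposed new method: oxidative addition of the acyl C–O bond of each aryl ester to zerovalent nickel gives an aroyl nickel aryloxide, and loss of CO from it followed by C–O reductive elimination from the remaining aryl nickel aryloxide bonds the phenolic oxygen to C1 of ring F and of ring G, the carbons that bore the carbonyl groups. The closest known reaction type is the nickel- or palladium-catalysed decarbonylative diaryl ether synthesis from aryl esters of azine carboxylic acids with this ligand, whereas electron-rich benzoates without a ring nitrogen have not been shown to react this way. No ring is closed and no stereocentre is formed. The step needs chemoselectivity for the two aryl esters over the methyl ester and the aryl methyl ethers, which is secured because only a phenoxide leaving group makes the acyl C–O bond weak enough for oxidative addition. It also needs reductive elimination to outpace escape of the aryloxide from nickel, which the strongly donating chelating ligand, the apolar solvent and the flanking methoxy groups (able to hold the aryloxide on the metal) are expected to favour; because acylation has already placed each oxygen on its crowded C4, the hindered side of both ethers never has to be attacked.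

Step 4
Reactants: 9 methyl 4-[3,5-dimethoxy-4-(3,4,5-trimethoxyphenoxy)phenoxy]-3,5-dimethoxybenzoate
Product: 10 {4-[3,5-dimethoxy-4-(3,4,5-trimethoxyphenoxy)phenoxy]-3,5-dimethoxyphenyl}methanol
Conditions: LiAlH4, THF, 0 °C; aqueous work-up
Reagents that add atoms: none
Why: Hydride reduction of the methyl ester to the benzylic alcohol, with diaryl ethers and aryl methyl ethers inert to LiAlH4.

Step 5
Reactants: 10 {4-[3,5-dimethoxy-4-(3,4,5-trimethoxyphenoxy)phenoxy]-3,5-dimethoxyphenyl}methanol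
Product: 11 4-[3,5-dimethoxy-4-(3,4,5-trimethoxyphenoxy)phenoxy]-3,5-dimethoxybenzaldehyde
Conditions: MnO2, CH2Cl2, rt
Reagents that add atoms: none
Why: Selective oxidation of an electron-rich benzylic alcohol to the aldehyde by activated MnO2, which does not over-oxidise.

Step 6
Reactants: 11 4-[3,5-dimethoxy-4-(3,4,5-trimethoxyphenoxy)phenoxy]-3,5-dimethoxybenzaldehyde
Product: 13 4-[3,5-dimethoxy-4-(3,4,5-trimethoxyphenoxy)phenoxy]-3,5-dimethoxyphenol (trimer EFG phenol), via aryl formate 12 (not isolated)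
Conditions: mCPBA, CH2Cl2, 0 °C to rt; then K2CO3 (cat.), MeOH, rt
Reagents that add atoms: mCPBA, O=C(OO)c1cccc(Cl)c1
Why: Baeyer–Villiger (Dakin-type) oxidation, in which the electron-rich 4-aryloxy-3,5-dimethoxyphenyl group migrates to oxygen to give the aryl formate, and methanolysis releases the phenol.

Step 7
Reactants: 13 trimer EFG phenol; 14 2-bromo-3,4,5-trimethoxybenzaldehyde
Product: 15 2-{4-[3,5-dimethoxy-4-(3,4,5-trimethoxyphenoxy)phenoxy]-3,5-dimethoxyphenoxy}-3,4,5-trimethoxybenzaldehyde (tetramer DEFG aldehyde, formyl on C1 of ring D)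
Conditions: CuI (20 mol%), N,N-dimethylglycine (40 mol%), Cs2CO3, 1,4-dioxane, 100 °C
Reagents that add atoms: none
Why: Ullmann diaryl ether coupling of an unhindered, electron-rich phenol with a bromide that is activated by its ortho-formyl group, a well-used pairing under ligand-assisted CuI catalysis.

Step 8
Reactants: 15 tetramer DEFG aldehyde
Product: 17 2-{4-[3,5-dimethoxy-4-(3,4,5-trimethoxyphenoxy)phenoxy]-3,5-dimethoxyphenoxy}-3,4,5-trimethoxyphenol (tetramer DEFG phenol, OH on C1 of ring D), via aryl formate 16 (not isolated)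
Conditions: mCPBA, CH2Cl2, 0 °C to rt; then K2CO3 (cat.), MeOH, rt
Reagents that add atoms: mCPBA, O=C(OO)c1cccc(Cl)c1
Why: Baeyer–Villiger (Dakin-type) oxidation of a benzaldehyde carrying ortho-aryloxy and para-methoxy donors, so that aryl migration to the formate is favoured before methanolysis.

Step 9
Reactants: 17 tetramer DEFG phenol; 18 4-bromo-3,5-dimethoxybenzaldehyde
Product: 19 3,5-dimethoxy-4-(tetramer DEFG oxy)benzaldehyde (pentamer CDEFG aldehyde, the oxygen of 17 bonded to C4 of ring C, formyl on C1 of ring C)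
Conditions: CuI (20 mol%), N,N-dimethylglycine (40 mol%), Cs2CO3, 1,4-dioxane, 110 °C
Reagents that add atoms: none
Why: Ullmann diaryl ether coupling in which the bromide, although flanked by two methoxy groups, is activated by the para-formyl group, as in known ligand-accelerated couplings of di-ortho-substituted aryl halides.

Step 10
Reactants: 19 pentamer CDEFG aldehyde
Product: 21 pentamer CDEFG phenol (OH on C1 of ring C), via aryl formate 20 (not isolated)
Conditions: mCPBA, CH2Cl2, 0 °C to rt; then K2CO3 (cat.), MeOH, rt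
Reagents that add atoms: mCPBA, O=C(OO)c1cccc(Cl)c1
Why: Baeyer–Villiger (Dakin-type) oxidation of the same 4-aryloxy-3,5-dimethoxybenzaldehyde type as in step 6, followed by formate methanolysis.

Step 11
Reactants: 21 pentamer CDEFG phenol; 18 4-bromo-3,5-dimethoxybenzaldehyde
Product: 22 3,5-dimethoxy-4-(pentamer CDEFG oxy)benzaldehyde (hexamer BCDEFG aldehyde, formyl on C1 of ring B)
Conditions: CuI (20 mol%), N,N-dimethylglycine (40 mol%), Cs2CO3, 1,4-dioxane, 110 °C
Reagents that add atoms: none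
Why: Ullmann diaryl ether coupling of a phenol with two free ortho positions and the formyl-activated bromide, easier than step 9 because the nucleophile is unhindered.

Step 12
Reactants: 22 hexamer BCDEFG aldehyde
Product: 24 hexamer BCDEFG phenol (OH on C1 of ring B), via aryl formate 23 (not isolated)
Conditions: mCPBA, CH2Cl2, 0 °C to rt; then K2CO3 (cat.), MeOH, rt
Reagents that add atoms: mCPBA, O=C(OO)c1cccc(Cl)c1
Why: Baeyer–Villiger (Dakin-type) oxidation and methanolysis exactly as in steps 6 and 10.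

Step 13
Reactants: 24 hexamer BCDEFG phenol; 25 2-iodo-1,3,5-trimethoxybenzene (excess)
Product: 26 heptamer heptadecamethyl ether (ring A as 2,4,6-trimethoxyphenyl)
Conditions: CuI (20 mol%), picolinic acid (40 mol%), K3PO4, DMSO, 100 °C
Reagents that add atoms: none
Why: Ullmann diaryl ether coupling of an unhindered phenol with a di-ortho-methoxy aryl iodide under a CuI–picolinic acid system suited to hindered partners, with the cheap iodide in excess.

Step 14
Reactants: 26 heptamer heptadecamethyl ether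
Product: 27 CNP0304148.0 (target, seventeen free hydroxyl groups)
Conditions: BBr3 (large excess), CH2Cl2, −78 °C to rt, argon; then MeOH, H2O
Reagents that add atoms: none
Why: Lewis acid ether cleavage, in which BBr3 binds each methoxy oxygen and bromide removes the methyl group as MeBr, while diaryl ether C–O bonds offer no sp3 carbon and stay intact.

Compound list
1 | syringic acid | COc1cc(C(=O)O)cc(OC)c1O | starting material
2 | 3,4,5-trimethoxybenzoyl chloride | COc1cc(C(=O)Cl)cc(OC)c1OC | starting material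
3 | 3,5-dimethoxy-4-(3,4,5-trimethoxybenzoyloxy)benzoic acid | OC(=O)c1cc(OC)c(OC(=O)c2cc(OC)c(OC)c(OC)c2)c(OC)c1 | intermediate
4 | methyl syringate | COC(=O)c1cc(OC)c(O)c(OC)c1 | starting material
5 | 3,5-dimethoxy-4-(3,4,5-trimethoxybenzoyloxy)benzoyl chloride | O=C(Cl)c1cc(OC)c(OC(=O)c2cc(OC)c(OC)c(OC)c2)c(OC)c1 | intermediate
6 | methyl 4-[3,5-dimethoxy-4-(3,4,5-trimethoxybenzoyloxy)benzoyloxy]-3,5-dimethoxybenzoate (E–F–G triester) | COC(=O)c1cc(OC)c(OC(=O)c2cc(OC)c(OC(=O)c3cc(OC)c(OC)c(OC)c3)c(OC)c2)c(OC)c1 | intermediate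
7 | methyl 4-[3,5-dimethoxy-4-(3,4,5-trimethoxybenzoyloxy)phenoxy]-3,5-dimethoxybenzoate (E–O–F ether, F–G ester) | COC(=O)c1cc(OC)c(Oc2cc(OC)c(OC(=O)c3cc(OC)c(OC)c(OC)c3)c(OC)c2)c(OC)c1 | intermediate
8 | methyl 4-[3,5-dimethoxy-4-(3,4,5-trimethoxyphenoxy)benzoyloxy]-3,5-dimethoxybenzoate (F–O–G ether, E–F ester) | COC(=O)c1cc(OC)c(OC(=O)c2cc(OC)c(Oc3cc(OC)c(OC)c(OC)c3)c(OC)c2)c(OC)c1 | intermediate
9 | methyl 4-[3,5-dimethoxy-4-(3,4,5-trimethoxyphenoxy)phenoxy]-3,5-dimethoxybenzoate (trimer EFG methyl ester) | COC(=O)c1cc(OC)c(Oc2cc(OC)c(Oc3cc(OC)c(OC)c(OC)c3)c(OC)c2)c(OC)c1 | intermediate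
10 | {4-[3,5-dimethoxy-4-(3,4,5-trimethoxyphenoxy)phenoxy]-3,5-dimethoxyphenyl}methanol | OCc1cc(OC)c(Oc2cc(OC)c(Oc3cc(OC)c(OC)c(OC)c3)c(OC)c2)c(OC)c1 | intermediate
11 | 4-[3,5-dimethoxy-4-(3,4,5-trimethoxyphenoxy)phenoxy]-3,5-dimethoxybenzaldehyde | O=Cc1cc(OC)c(Oc2cc(OC)c(Oc3cc(OC)c(OC)c(OC)c3)c(OC)c2)c(OC)c1 | intermediate
12 | 4-[3,5-dimethoxy-4-(3,4,5-trimethoxyphenoxy)phenoxy]-3,5-dimethoxyphenyl formate | O=COc1cc(OC)c(Oc2cc(OC)c(Oc3cc(OC)c(OC)c(OC)c3)c(OC)c2)c(OC)c1 | intermediate
13 | 4-[3,5-dimethoxy-4-(3,4,5-trimethoxyphenoxy)phenoxy]-3,5-dimethoxyphenol (trimer EFG phenol) | Oc1cc(OC)c(Oc2cc(OC)c(Oc3cc(OC)c(OC)c(OC)c3)c(OC)c2)c(OC)c1 | intermediate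
14 | 2-bromo-3,4,5-trimethoxybenzaldehyde | O=Cc1cc(OC)c(OC)c(OC)c1Br | starting material
15 | 2-{4-[3,5-dimethoxy-4-(3,4,5-trimethoxyphenoxy)phenoxy]-3,5-dimethoxyphenoxy}-3,4,5-trimethoxybenzaldehyde (tetramer DEFG aldehyde) | O=Cc1cc(OC)c(OC)c(OC)c1Oc1cc(OC)c(Oc2cc(OC)c(Oc3cc(OC)c(OC)c(OC)c3)c(OC)c2)c(OC)c1 | intermediate
16 | formate of tetramer DEFG phenol | O=COc1cc(OC)c(OC)c(OC)c1Oc1cc(OC)c(Oc2cc(OC)c(Oc3cc(OC)c(OC)c(OC)c3)c(OC)c2)c(OC)c1 | intermediate
17 | 2-{4-[3,5-dimethoxy-4-(3,4,5-trimethoxyphenoxy)phenoxy]-3,5-dimethoxyphenoxy}-3,4,5-trimethoxyphenol (tetramer DEFG phenol) | Oc1cc(OC)c(OC)c(OC)c1Oc1cc(OC)c(Oc2cc(OC)c(Oc3cc(OC)c(OC)c(OC)c3)c(OC)c2)c(OC)c1 | intermediate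
18 | 4-bromo-3,5-dimethoxybenzaldehyde | O=Cc1cc(OC)c(Br)c(OC)c1 | starting material
19 | pentamer CDEFG aldehyde (oxygen of 17 on C4 of 3,5-dimethoxybenzaldehyde) | O=Cc1cc(OC)c(Oc2cc(OC)c(OC)c(OC)c2Oc2cc(OC)c(Oc3cc(OC)c(Oc4cc(OC)c(OC)c(OC)c4)c(OC)c3)c(OC)c2)c(OC)c1 | intermediate
20 | formate of pentamer CDEFG phenol | O=COc1cc(OC)c(Oc2cc(OC)c(OC)c(OC)c2Oc2cc(OC)c(Oc3cc(OC)c(Oc4cc(OC)c(OC)c(OC)c4)c(OC)c3)c(OC)c2)c(OC)c1 | intermediate
21 | pentamer CDEFG phenol (OH on C1 of ring C) | Oc1cc(OC)c(Oc2cc(OC)c(OC)c(OC)c2Oc2cc(OC)c(Oc3cc(OC)c(Oc4cc(OC)c(OC)c(OC)c4)c(OC)c3)c(OC)c2)c(OC)c1 | intermediate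
22 | hexamer BCDEFG aldehyde (oxygen of 21 on C4 of 3,5-dimethoxybenzaldehyde) | O=Cc1cc(OC)c(Oc2cc(OC)c(Oc3cc(OC)c(OC)c(OC)c3Oc3cc(OC)c(Oc4cc(OC)c(Oc5cc(OC)c(OC)c(OC)c5)c(OC)c4)c(OC)c3)c(OC)c2)c(OC)c1 | intermediate
23 | formate of hexamer BCDEFG phenol | O=COc1cc(OC)c(Oc2cc(OC)c(Oc3cc(OC)c(OC)c(OC)c3Oc3cc(OC)c(Oc4cc(OC)c(Oc5cc(OC)c(OC)c(OC)c5)c(OC)c4)c(OC)c3)c(OC)c2)c(OC)c1 | intermediate
24 | hexamer BCDEFG phenol (OH on C1 of ring B) | Oc1cc(OC)c(Oc2cc(OC)c(Oc3cc(OC)c(OC)c(OC)c3Oc3cc(OC)c(Oc4cc(OC)c(Oc5cc(OC)c(OC)c(OC)c5)c(OC)c4)c(OC)c3)c(OC)c2)c(OC)c1 | intermediate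
25 | 2-iodo-1,3,5-trimethoxybenzene | COc1cc(OC)c(I)c(OC)c1 | starting material
26 | heptamer heptadecamethyl ether | COc1cc(OC)c(Oc2cc(OC)c(Oc3cc(OC)c(Oc4cc(OC)c(OC)c(OC)c4Oc4cc(OC)c(Oc5cc(OC)c(Oc6cc(OC)c(OC)c(OC)c6)c(OC)c5)c(OC)c4)c(OC)c3)c(OC)c2)c(OC)c1 | intermediate
27 | CNP0304148.0 | Oc1cc(O)c(Oc2cc(O)c(Oc3cc(O)c(Oc4cc(O)c(O)c(O)c4Oc4cc(O)c(Oc5cc(O)c(Oc6cc(O)c(O)c(O)c6)c(O)c5)c(O)c4)c(O)c3)c(O)c2)c(O)c1 | target

Total steps: 14. Longest linear sequence: 14 steps (1 to 27); compounds 2, 4, 14, 18 and 25 enter as purchased materials.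

Steps most likely to fail

Step 3. After oxidative addition the aryloxide may leave nickel faster than CO is lost and the C–O bond is closed, which would exchange fragments between molecules or reduce the aryl group, and bound CO may stall the catalyst. The fallback uses known chemistry and sets out from methyl syringate 4. Ullmann coupling with purchased 4-bromo-2,6-dimethoxybenzaldehyde (CuI, N,N-dimethylglycine, Cs2CO3, dioxane, 100 °C) should give methyl 4-(4-formyl-3,5-dimethoxyphenoxy)-3,5-dimethoxybenzoate F1. mCPBA should convert this into methyl 4-(4-formyloxy-3,5-dimethoxyphenoxy)-3,5-dimethoxybenzoate F2, and methanolysis (K2CO3, MeOH) should give methyl 4-(4-hydroxy-3,5-dimethoxyphenoxy)-3,5-dimethoxybenzoate F3. Ullmann coupling of this hindered phenol with purchased 5-iodo-1,2,3-trimethoxybenzene (CuI, picolinic acid, K3PO4, DMSO, 90 °C) comes back to the route at 9.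

Step 13. Substitution at the electron-rich iodide flanked by two methoxy groups may be sluggish, so that reductive loss of iodine and oxidation of the phenoxide compete. The fallback sets out from 24 and carries the para oxygen of ring A as a formyl group. Coupling with bromide 18 under the conditions of step 11 should give the heptamer aldehyde with ring A as 4-formyl-2,6-dimethoxyphenyl F4. Dakin oxidation with mCPBA should give the corresponding aryl formate F5, and methanolysis the heptamer phenol with a free para hydroxyl on ring A F6. BBr3 under the conditions of step 14 then cleaves the sixteen methyl ethers and comes back to the route at 27.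

Step 14. Cleavage of seventeen methyl ethers may stop short, and the free polyphenol may oxidise in air during work-up and purification. The fallback sets out from 26 and isolates the product through a stable derivative. After BBr3 treatment the crude product is acetylated with Ac2O–pyridine to the heptadecaacetate of the target F7, which can be chromatographed on silica gel and separated from partly methylated material. Deacetylation with catalytic NaOMe in degassed MeOH, followed by acidic resin, comes back to the route at 27.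

Further compounds
F1 | step 3 | methyl 4-(4-formyl-3,5-dimethoxyphenoxy)-3,5-dimethoxybenzoate | COC(=O)c1cc(OC)c(Oc2cc(OC)c(C=O)c(OC)c2)c(OC)c1
F2 | step 3 | methyl 4-(4-formyloxy-3,5-dimethoxyphenoxy)-3,5-dimethoxybenzoate | COC(=O)c1cc(OC)c(Oc2cc(OC)c(OC=O)c(OC)c2)c(OC)c1
F3 | step 3 | methyl 4-(4-hydroxy-3,5-dimethoxyphenoxy)-3,5-dimethoxybenzoate | COC(=O)c1cc(OC)c(Oc2cc(OC)c(O)c(OC)c2)c(OC)c1
F4 | step 13 | heptamer aldehyde with ring A as 4-formyl-2,6-dimethoxyphenyl | O=Cc1cc(OC)c(Oc2cc(OC)c(Oc3cc(OC)c(Oc4cc(OC)c(OC)c(OC)c4Oc4cc(OC)c(Oc5cc(OC)c(Oc6cc(OC)c(OC)c(OC)c6)c(OC)c5)c(OC)c4)c(OC)c3)c(OC)c2)c(OC)c1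
F5 | step 13 | heptamer aryl formate with ring A as 4-formyloxy-2,6-dimethoxyphenyl | O=COc1cc(OC)c(Oc2cc(OC)c(Oc3cc(OC)c(Oc4cc(OC)c(OC)c(OC)c4Oc4cc(OC)c(Oc5cc(OC)c(Oc6cc(OC)c(OC)c(OC)c6)c(OC)c5)c(OC)c4)c(OC)c3)c(OC)c2)c(OC)c1
F6 | step 13 | heptamer hexadecamethyl ether with free para hydroxyl on ring A | Oc1cc(OC)c(Oc2cc(OC)c(Oc3cc(OC)c(Oc4cc(OC)c(OC)c(OC)c4Oc4cc(OC)c(Oc5cc(OC)c(Oc6cc(OC)c(OC)c(OC)c6)c(OC)c5)c(OC)c4)c(OC)c3)c(OC)c2)c(OC)c1
F7 | step 14 | heptadecaacetate of the target | CC(=O)Oc1cc(OC(C)=O)c(Oc2cc(OC(C)=O)c(Oc3cc(OC(C)=O)c(Oc4cc(OC(C)=O)c(OC(C)=O)c(OC(C)=O)c4Oc4cc(OC(C)=O)c(Oc5cc(OC(C)=O)c(Oc6cc(OC(C)=O)c(OC(C)=O)c(OC(C)=O)c6)c(OC(C)=O)c5)c(OC(C)=O)c4)c(OC(C)=O)c3)c(OC(C)=O)c2)c(OC(C)=O)c1
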